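The route rests on disconnecting the quinone ring (C1–C4, C4a, C8a) at C3–C4 and C1–C2. The carbonyl carbons C1 and C4 and the fusion atoms C8a and C4a are read as the four-membered ring of the symmetrical 3,6-dimethoxybenzocyclobutene-1,2-dione, and C2=C3, with C1' on C2, as a terminal alkene joined through C2 to one dione carbonyl by a vinyllithium addition. Heating the resulting 2-alkenyl-2-hydroxybenzocyclobutenone opens the strained ring to an o-quinoid vinylketene, and a 6π closure forms C3–C4, so that one operation converts the four-membered ring into the six-membered ring of a 2-substituted naphthalene-1,4-diol. C1' is set beforehand by asymmetric ynone reduction and carried as a silyl ether.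

Key step: step 11

Remark: the key-step precursor is made and used as the mixture of both epimers at its ring carbinol carbon, which becomes sp2 in the key step, and the naphthazarin tautomers of the target are treated as one compound.

Step 1
Reactants: 1 2-bromo-1,4-dimethoxybenzene; 2 1,1-diethoxyethene
Product: 5 3,6-dimethoxybenzocyclobutenone, via dimethoxybenzyne 3 (not isolated), via diethyl ketal 4 (not isolated)
Conditions: NaNH2, THF, reflux; then 1 M HCl, THF, rt
Reagents that add atoms: water, O
Why: Sodium amide removes HBr to give the symmetrical 3,6-dimethoxybenzyne, which the nucleophilic ketene acetal traps in a [2+2] cycloaddition that can give only one regioisomer, and dilute acid then hydrolyses the strained ketal without touching the aryl methyl ethers (aryne [2+2] cycloaddition, acetal hydrolysis).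

Step 2
Reactants: 5 3,6-dimethoxybenzocyclobutenone
Product: 6 2,2-dibromo-3,6-dimethoxybenzocyclobutenone
Conditions: NBS (2.2 equiv), (BzO)2 (cat.), PhCF3, reflux, hν
Reagents that add atoms: N-bromosuccinimide, O=C1CCC(=O)N1Br
Why: The ring CH2 is both benzylic and α to the carbonyl, so radical-chain bromination in a non-polar solvent should replace both hydrogens there faster than it attacks the methoxy groups or the ring (Wohl–Ziegler bromination).

Step 3
Reactants: 6 2,2-dibromo-3,6-dimethoxybenzocyclobutenone
Product: 7 3,6-dimethoxybenzocyclobutene-1,2-dione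
Conditions: 50% aq H2SO4, 60 °C
Reagents that add atoms: water, O
Why: Ionisation of a C–Br bond next to the electron-rich arene and capture by water turn the gem-dibromide into the second carbonyl, a standard way from benzocyclobutenones to benzocyclobutenediones, and the acid leaves the methyl ethers intact (gem-dihalide hydrolysis).

Step 4
Reactants: 8 4-methylpent-3-enoic acid
Product: 10 N-methoxy-N,4-dimethylpent-3-enamide, via acyl imidazole 9 (not isolated)
Conditions: CDI, CH2Cl2, rt; then MeNHOMe·HCl, rt
Reagents that add atoms: N,O-dimethylhydroxylamine hydrochloride, CNOC.Cl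
Why: Activation of the acid as its acyl imidazole and aminolysis by the hydroxylamine proceed without strong base, so the β,γ-double bond should stay out of conjugation (Weinreb amide formation).

Step 5
Reactants: 10 N-methoxy-N,4-dimethylpent-3-enamide; 11 ethynyltrimethylsilane
Product: 13 6-methyl-1-(trimethylsilyl)hept-5-en-1-yn-3-one, via lithium acetylide 12 (not isolated)
Conditions: n-BuLi, THF, −78 °C; then 10, −78 to −20 °C; poured into cold 1 M HCl
Reagents that add atoms: none
Why: The acetylide adds once to the Weinreb amide to give a chelated tetrahedral adduct that collapses to the ynone only on acidic quench, which also protonates the released amine before it can add to the ynone (Weinreb ketone synthesis).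

Step 6
Reactants: 13 6-methyl-1-(trimethylsilyl)hept-5-en-1-yn-3-one
Product: 14 (3R)-6-methyl-1-(trimethylsilyl)hept-5-en-1-yn-3-ol
Conditions: Ru[(R,R)-TsDPEN](p-cymene) (1 mol%), i-PrOH, rt
Reagents that add atoms: none
Why: Noyori asymmetric transfer hydrogenation reduces alkynyl ketones under neutral conditions with the alkynyl group taking the place of the aryl group in the catalyst's CH/π-controlled transition state, so the (R,R)-catalyst should deliver hydride to the face that gives the (R)-carbinol and thereby set the only stereocentre of the target, without reducing the alkyne or shifting the β,γ-alkene.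

Step 7
Reactants: 14 (3R)-6-methyl-1-(trimethylsilyl)hept-5-en-1-yn-3-ol
Product: 15 tert-butyldimethyl{[(3R)-6-methyl-1-(trimethylsilyl)hept-5-en-1-yn-3-yl]oxy}silane
Conditions: TBSCl, imidazole, DMF, rt
Reagents that add atoms: tert-butyldimethylsilyl chloride, CC(C)(C)[Si](C)(C)Cl
Why: Imidazole-promoted silylation of the unhindered secondary propargylic alcohol occurs at oxygen and leaves the stereocentre untouched (silyl ether formation).

Step 8
Reactants: 15 tert-butyldimethyl{[(3R)-6-methyl-1-(trimethylsilyl)hept-5-en-1-yn-3-yl]oxy}silane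
Product: 16 tert-butyldimethyl{[(3R)-6-methylhept-5-en-1-yn-3-yl]oxy}silane
Conditions: K2CO3, MeOH, rt
Reagents that add atoms: none
Why: Methoxide attacks the trimethylsilyl group and expels the acetylide, a far better leaving group than an alkoxide, so the C–Si bond is cleaved while the bulkier O–TBS ether stays (base-mediated protodesilylation).

Step 9
Reactants: 16 tert-butyldimethyl{[(3R)-6-methylhept-5-en-1-yn-3-yl]oxy}silane
Product: 18 {[(3R)-2-bromo-6-methylhepta-1,5-dien-3-yl]oxy}(tert-butyl)dimethylsilane, via bromoalkenylborane 17 (not isolated)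
Conditions: B-Br-9-BBN, CH2Cl2, 0 °C; then AcOH, 0 °C to rt
Reagents that add atoms: B-bromo-9-borabicyclo[3.3.1]nonane, BrB1C2CCCC1CCC2
Why: The B–Br bond adds syn across the terminal alkyne only, with boron at the terminal carbon and bromine at the internal one, and acetic acid then cleaves the alkenyl C–B bond with retention to leave the 2-bromo-1-alkene while the trisubstituted alkene and the silyloxy stereocentre take no part (bromoboration, protodeboronation).

Step 10
Reactants: 18 {[(3R)-2-bromo-6-methylhepta-1,5-dien-3-yl]oxy}(tert-butyl)dimethylsilane; 7 3,6-dimethoxybenzocyclobutene-1,2-dione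
Product: 20 2-[(3R)-3-(tert-butyldimethylsilyloxy)-6-methylhepta-1,5-dien-2-yl]-2-hydroxy-3,6-dimethoxybenzocyclobuten-1(2H)-one, via vinyllithium 19 (not isolated)
Conditions: t-BuLi (2.0 equiv), Et2O, −78 °C; then cannulated into 7 (1.2 equiv), THF, −78 °C; aq NH4Cl at −78 °C
Reagents that add atoms: none
Why: Bromine–lithium exchange at −78 °C gives the 1-substituted vinyllithium, which is slow to lose silanolate at that temperature and adds once to the strained, highly electrophilic dione because the lithium alkoxide formed deactivates the neighbouring carbonyl and inverse addition keeps the dione in excess; the dione is symmetrical, so either carbonyl gives the same product, and the new carbinol centre arises as an inconsequential mixture of epimers (halogen–lithium exchange, 1,2-addition to a ketone).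

Step 11
Reactants: 20 2-[(3R)-3-(tert-butyldimethylsilyloxy)-6-methylhepta-1,5-dien-2-yl]-2-hydroxy-3,6-dimethoxybenzocyclobuten-1(2H)-one
Product: 23 2-[(1R)-1-(tert-butyldimethylsilyloxy)-4-methylpent-3-enyl]-5,8-dimethoxynaphthalene-1,4-diol, via vinylketene 21 (not isolated), via keto tautomer 22 (not isolated)
Conditions: xylenes (degassed, 0.01 M), 140 °C, Ar
Reagents that add atoms: none
Why: Heating induces a conrotatory 4π electrocyclic opening of the cyclobutenone that breaks the strained bond between the carbonyl carbon and the carbinol carbon and gives the o-quinoid vinylketene 21. The six-membered ring then closes by a thermally allowed disrotatory 6π electrocyclization of the triene made of the ketene C=C, the exocyclic enol C=C and the side-chain alkene, in which the ketene carbon bonds to the terminal CH2 (the C3–C4 bond of the target), and enolization of the 2H-naphthalen-1-one 22 restores the benzene ring and gives the diol. The closest known reaction type is the thermal ring expansion of 4-alkenyl- and 4-aryl-4-hydroxycyclobutenones and of 2-alkenyl-2-hydroxybenzocyclobutenones to hydroquinones and naphthalene-1,4-diols. No stereocentre is created, since the ring carbinol carbon becomes sp2 (both epimers of 20 converge) and C1' lies outside the reacting π system as a silyl ether and keeps its (R) configuration. The selectivity needed is torquoselectivity that turns the alkenyl group inward, next to the ketene, and the hydroxyl group on the same carbon secures it because a donor substituent rotates outward in cyclobutenone openings, here helped by a hydrogen bond to the neighbouring methoxy oxygen. Loss of four-ring strain and aromatization make the sequence irreversible, while high dilution and exclusion of air keep the ketene and the hydroquinone from bimolecular capture and oxidation.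

Step 12
Reactants: 23 2-[(1R)-1-(tert-butyldimethylsilyloxy)-4-methylpent-3-enyl]-5,8-dimethoxynaphthalene-1,4-diol
Product: 24 2-[(1R)-1-(tert-butyldimethylsilyloxy)-4-methylpent-3-enyl]-5,8-dimethoxynaphthalene-1,4-dione
Conditions: Ag2O, MgSO4, Et2O, rt
Reagents that add atoms: none
Why: The naphthalene-1,4-diol is by far the most easily oxidised group in the molecule, so silver(I) oxide should dehydrogenate it to the quinone under neutral, anhydrous conditions that leave the silyl ether, the alkene and the dimethoxy ring alone (hydroquinone oxidation).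

Step 13
Reactants: 24 2-[(1R)-1-(tert-butyldimethylsilyloxy)-4-methylpent-3-enyl]-5,8-dimethoxynaphthalene-1,4-dione
Product: 25 2-[(1R)-1-hydroxy-4-methylpent-3-enyl]-5,8-dimethoxynaphthalene-1,4-dione
Conditions: HF·pyridine, pyridine, THF, 0 °C to rt
Reagents that add atoms: none
Why: Pyridine-buffered hydrogen fluoride cleaves the Si–O bond at silicon, so the C1'–O bond is never broken and the configuration is kept, and the absence of free base protects the quinone (fluoride-mediated desilylation).

Step 14
Reactants: 25 2-[(1R)-1-hydroxy-4-methylpent-3-enyl]-5,8-dimethoxynaphthalene-1,4-dione; 26 butanoic anhydride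
Product: 27 (1R)-1-(5,8-dimethoxy-1,4-dioxo-1,4-dihydronaphthalen-2-yl)-4-methylpent-3-enyl butanoate
Conditions: DMAP (cat.), pyridine, CH2Cl2, 0 °C to rt
Reagents that add atoms: none
Why: DMAP-catalysed acyl transfer esterifies the secondary alcohol at oxygen with retention under mild conditions, and the butanoate then shields C1' during the final oxidation (DMAP-catalysed acylation).

Step 15
Reactants: 27 (1R)-1-(5,8-dimethoxy-1,4-dioxo-1,4-dihydronaphthalen-2-yl)-4-methylpent-3-enyl butanoate
Product: 29 butylshikonin, via naphthodiquinone 28 (not isolated)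
Conditions: AgO, 6 M HNO3, 1,4-dioxane, rt, short contact; then aq Na2S2O4, 0 °C
Reagents that add atoms: water, O
Why: Silver(II) in nitric acid is a strong enough one-electron oxidant to take the acyl-deactivated dimethoxy ring to a second quinone by ipso attack of water and loss of methanol, a conversion established for 5,8-dimethoxy-1,4-naphthoquinones bearing a 1-acyloxyalkyl side chain, and the mild two-electron reduction with dithionite then returns the diquinone to the naphthazarin without affecting the ester or the stereocentre (oxidative demethylation, quinone reduction).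

Compound list
1 | 2-bromo-1,4-dimethoxybenzene | COc1ccc(OC)c(Br)c1 | starting material
2 | 1,1-diethoxyethene | C=C(OCC)OCC | starting material
3 | 3,6-dimethoxybenzyne (1,2-didehydro-3,6-dimethoxybenzene, in situ) | COC1=CC=C(OC)C#C1 | intermediate
4 | 7,7-diethoxy-2,5-dimethoxybicyclo[4.2.0]octa-1,3,5-triene (in situ) | CCOC1(OCC)Cc2c(OC)ccc(OC)c21 | intermediate
5 | 3,6-dimethoxybenzocyclobutenone (2,5-dimethoxybicyclo[4.2.0]octa-1,3,5-trien-7-one) | COc1ccc(OC)c2c1CC2=O | intermediate
6 | 2,2-dibromo-3,6-dimethoxybenzocyclobutenone | COc1ccc(OC)c2c1C(Br)(Br)C2=O | intermediate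
7 | 3,6-dimethoxybenzocyclobutene-1,2-dione | COc1ccc(OC)c2c1C(=O)C2=O | intermediate
8 | 4-methylpent-3-enoic acid | CC(C)=CCC(=O)O | starting material
9 | 1-(1H-imidazol-1-yl)-4-methylpent-3-en-1-one (in situ) | CC(C)=CCC(=O)n1ccnc1 | intermediate
10 | N-methoxy-N,4-dimethylpent-3-enamide | CON(C)C(=O)CC=C(C)C | intermediate
11 | ethynyltrimethylsilane | C#C[Si](C)(C)C | starting material
12 | lithium (trimethylsilyl)acetylide (in situ) | [Li]C#C[Si](C)(C)C | intermediate
13 | 6-methyl-1-(trimethylsilyl)hept-5-en-1-yn-3-one | CC(C)=CCC(=O)C#C[Si](C)(C)C | intermediate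
14 | (3R)-6-methyl-1-(trimethylsilyl)hept-5-en-1-yn-3-ol | C[Si](C)(C)C#C[C@H](O)CC=C(C)C | intermediate
15 | tert-butyldimethyl{[(3R)-6-methyl-1-(trimethylsilyl)hept-5-en-1-yn-3-yl]oxy}silane | C[Si](C)(C)C#C[C@H](O[Si](C)(C)C(C)(C)C)CC=C(C)C | intermediate
16 | tert-butyldimethyl{[(3R)-6-methylhept-5-en-1-yn-3-yl]oxy}silane | C#C[C@H](O[Si](C)(C)C(C)(C)C)CC=C(C)C | intermediate
17 | 9-[(1Z,3R)-2-bromo-3-(tert-butyldimethylsilyloxy)-6-methylhepta-1,5-dien-1-yl]-9-borabicyclo[3.3.1]nonane (in situ) | Br/C(=C\B1C2CCCC1CCC2)[C@H](O[Si](C)(C)C(C)(C)C)CC=C(C)C | intermediate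
18 | {[(3R)-2-bromo-6-methylhepta-1,5-dien-3-yl]oxy}(tert-butyl)dimethylsilane | C=C(Br)[C@H](O[Si](C)(C)C(C)(C)C)CC=C(C)C | intermediate
19 | [(3R)-3-(tert-butyldimethylsilyloxy)-6-methylhepta-1,5-dien-2-yl]lithium (in situ) | [Li]C(=C)[C@H](O[Si](C)(C)C(C)(C)C)CC=C(C)C | intermediate
20 | 2-[(3R)-3-(tert-butyldimethylsilyloxy)-6-methylhepta-1,5-dien-2-yl]-2-hydroxy-3,6-dimethoxybenzocyclobuten-1(2H)-one (both epimers at C2) | C=C([C@H](O[Si](C)(C)C(C)(C)C)CC=C(C)C)C1(O)C(=O)c2c(OC)ccc(OC)c21 | intermediate
21 | {6-[(3R)-3-(tert-butyldimethylsilyloxy)-1-hydroxy-6-methyl-2-methylidenehept-5-en-1-ylidene]-2,5-dimethoxycyclohexa-2,4-dien-1-ylidene}methanone (hydroxyl turned outward, in situ) | O=C=C1C(OC)=CC=C(OC)/C1=C(\O)C(=C)[C@H](O[Si](C)(C)C(C)(C)C)CC=C(C)C | intermediate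
22 | 3-[(1R)-1-(tert-butyldimethylsilyloxy)-4-methylpent-3-enyl]-4-hydroxy-5,8-dimethoxynaphthalen-1(2H)-one (in situ) | O=C1CC([C@H](O[Si](C)(C)C(C)(C)C)CC=C(C)C)=C(O)c2c(OC)ccc(OC)c21 | intermediate
23 | 2-[(1R)-1-(tert-butyldimethylsilyloxy)-4-methylpent-3-enyl]-5,8-dimethoxynaphthalene-1,4-diol | CC(C)=CC[C@@H](O[Si](C)(C)C(C)(C)C)c1cc(O)c2c(OC)ccc(OC)c2c1O | intermediate
24 | 2-[(1R)-1-(tert-butyldimethylsilyloxy)-4-methylpent-3-enyl]-5,8-dimethoxynaphthalene-1,4-dione | CC(C)=CC[C@@H](O[Si](C)(C)C(C)(C)C)C1=CC(=O)c2c(OC)ccc(OC)c2C1=O | intermediate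
25 | 2-[(1R)-1-hydroxy-4-methylpent-3-enyl]-5,8-dimethoxynaphthalene-1,4-dione | CC(C)=CC[C@@H](O)C1=CC(=O)c2c(OC)ccc(OC)c2C1=O | intermediate
26 | butanoic anhydride | CCCC(=O)OC(=O)CCC | starting material
27 | (1R)-1-(5,8-dimethoxy-1,4-dioxo-1,4-dihydronaphthalen-2-yl)-4-methylpent-3-enyl butanoate | CCCC(=O)O[C@H](CC=C(C)C)C1=CC(=O)c2c(OC)ccc(OC)c2C1=O | intermediate
28 | (1R)-4-methyl-1-(1,4,5,8-tetraoxo-1,4,5,8-tetrahydronaphthalen-2-yl)pent-3-enyl butanoate (in situ) | CCCC(=O)O[C@H](CC=C(C)C)C1=CC(=O)C2=C(C1=O)C(=O)C=CC2=O | intermediate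
29 | butylshikonin, (1R)-1-(5,8-dihydroxy-1,4-dioxo-1,4-dihydronaphthalen-2-yl)-4-methylpent-3-enyl butanoate | CCCC(=O)O[C@H](CC=C(C)C)C1=CC(=O)c2c(O)ccc(O)c2C1=O | target

Total step count: 15. Longest linear sequence: 12 steps (steps 4 to 15, from 8); the dione 7 is made in a three-step side branch (steps 1 to 3).

Steps most likely to fail

Step 15. The acyl-deactivated dimethoxy ring may be oxidised only slowly, so that silver(II) and nitric acid begin to degrade the trisubstituted alkene. Alternatively, the diquinone may be over-reduced by dithionite and then lose butanoate. The fallback sets out from 25 and comes back to the route at 29; it oxidises the dimethoxy ring while that ring is still electron-rich. Reductive acylation of 25 (Zn dust, butanoic anhydride 26, pyridine, DMAP) would give the tris-butanoate (1R)-1-[1,4-bis(butanoyloxy)-5,8-dimethoxynaphthalen-2-yl]-4-methylpent-3-enyl butanoate F1. Cerium(IV) ammonium nitrate in aqueous acetonitrile at 0 °C should then oxidise only the dimethoxy ring, the bis(acyloxy) ring being deactivated, to (1R)-1-[1,4-bis(butanoyloxy)-5,8-dioxo-5,8-dihydronaphthalen-2-yl]-4-methylpent-3-enyl butanoate F2. Brief methanolysis (NaHCO3, MeOH, 0 °C) would cleave the two activated aryl esters and leave the secondary alkyl ester, giving 29.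

Step 11. At the temperature needed to open the benzo-fused four-membered ring, the free hydroquinone may lose silanol from C1' through an o-quinone methide. The ketene may also be captured by hydroxyl groups before it cyclises. The fallback sets out from 16 and 7 and comes back to the route at 24; it uses the alkynyl variant of the ring expansion, which reaches the quinone without a free hydroquinone. Deprotonation of 16 (n-BuLi, THF, −78 °C) would give lithium (3R)-3-(tert-butyldimethylsilyloxy)-6-methylhept-5-en-1-yn-1-ide F3. Its addition to 7 at −78 °C would give 2-[(3R)-3-(tert-butyldimethylsilyloxy)-6-methylhept-5-en-1-yn-1-yl]-2-hydroxy-3,6-dimethoxybenzocyclobuten-1(2H)-one F4. Thermolysis of this carbinol (degassed xylenes, 140 °C) should proceed by ring opening, bonding of the ketene carbon to the distal alkyne carbon and hydrogen transfer from the hydroxyl group, and give 24 directly. Alkyl-substituted alkynes favour this six-membered closure over the five-membered alternative.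

Step 10. The β-silyloxy vinyllithium may eliminate silanolate before it adds. A second equivalent may also attack the remaining carbonyl, or the lithium alkoxide of the ketol may open the four-membered ring. The fallback sets out from 7 and comes back to the route at 20; it masks one carbonyl. Monoketalisation of 7 (1,2-bis(trimethylsilyloxy)ethane, TMSOTf cat., CH2Cl2, −78 °C) would give 2',5'-dimethoxyspiro[1,3-dioxolane-2,7'-bicyclo[4.2.0]octa[1,3,5]trien]-8'-one F5. Addition of 19 to its only carbonyl would give 8'-[(3R)-3-(tert-butyldimethylsilyloxy)-6-methylhepta-1,5-dien-2-yl]-2',5'-dimethoxyspiro[1,3-dioxolane-2,7'-bicyclo[4.2.0]octa[1,3,5]trien]-8'-ol F6, whose alkoxide can neither be attacked again nor open to a ketene. Hydrolysis of the ketal with oxalic acid on wet silica gel in CH2Cl2 would then release 20.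

Further compounds
F1 | step 15 | (1R)-1-[1,4-bis(butanoyloxy)-5,8-dimethoxynaphthalen-2-yl]-4-methylpent-3-enyl butanoate | CCCC(=O)O[C@H](CC=C(C)C)c1cc(OC(=O)CCC)c2c(OC)ccc(OC)c2c1OC(=O)CCC
F2 | step 15 | (1R)-1-[1,4-bis(butanoyloxy)-5,8-dioxo-5,8-dihydronaphthalen-2-yl]-4-methylpent-3-enyl butanoate | CCCC(=O)O[C@H](CC=C(C)C)c1cc(OC(=O)CCC)c2C(=O)C=CC(=O)c2c1OC(=O)CCC
F3 | step 11 | lithium (3R)-3-(tert-butyldimethylsilyloxy)-6-methylhept-5-en-1-yn-1-ide | [Li]C#C[C@H](O[Si](C)(C)C(C)(C)C)CC=C(C)C
F4 | step 11 | 2-[(3R)-3-(tert-butyldimethylsilyloxy)-6-methylhept-5-en-1-yn-1-yl]-2-hydroxy-3,6-dimethoxybenzocyclobuten-1(2H)-one | OC1(C#C[C@H](O[Si](C)(C)C(C)(C)C)CC=C(C)C)C(=O)c2c(OC)ccc(OC)c21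
F5 | step 10 | 2',5'-dimethoxyspiro[1,3-dioxolane-2,7'-bicyclo[4.2.0]octa[1,3,5]trien]-8'-one | COc1ccc(OC)c2c1C(=O)C21OCCO1
F6 | step 10 | 8'-[(3R)-3-(tert-butyldimethylsilyloxy)-6-methylhepta-1,5-dien-2-yl]-2',5'-dimethoxyspiro[1,3-dioxolane-2,7'-bicyclo[4.2.0]octa[1,3,5]trien]-8'-ol | C=C([C@H](O[Si](C)(C)C(C)(C)C)CC=C(C)C)C1(O)c2c(OC)ccc(OC)c2C12OCCO2
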